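## The problem

Compound 36 is a cis-fused decalin (ring A: C1–C5 and C10; ring B: C5–C10). It carries a 2-methoxy-4-pyranone on a methylene group (C11) at C9, an exocyclic methylene at C8, a hydroxyl at C3 and, at C4, a methyl group and a C1′–C3′ chain ending in a tertiary formate. Five stereocentres (C3, C4, C5, C9, C10) must be set, two of them quaternary and 1,3-related (C4, C10). With α defined as the face of the C10 methyl group, H5 and the C4 methyl are α, while C1′, the C3 hydroxyl and C11 are β. Once C10 is fixed it can control C5 and C4 if ring B is closed from a chain on C10, and the rigid polycycle can then control C3. C9 is controlled by none of these, so it must be set early and shielded from epimerisation whenever C8 or C11 is a carbonyl carbon. The fragile parts are the tertiary formate beside a free secondary alcohol, the exocyclic alkene allylic to C9–H, and the α-methoxy-γ-pyranone, which must be methylated on the correct oxygen. The enabling feature is that C1′ (on C4), C6 (on C5) and C9 (on C10) all lie on the β face. A two-carbon unit C6–C1′ can therefore be laid across the C4=C5 bond of a ring A enone from a chain C9–C8–C7 on C10, closing ring B. The C6–C1′ bond is cut afterwards, so that C1′ becomes the first chain carbon and C6 is reduced to the methylene group the target needs.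

## Retrosynthesis

**Formate and C3–O (36 ⇐ 35 ⇐ 34).** The formyl C–O bond is cut last but one. A free C3 hydroxyl would be formylated before the tertiary one, so C3–O stays silylated in 35 and 34. Placing the formate earlier would expose it to acid, ylide and Grignard reagents. The forward steps must acylate a tertiary alcohol and then remove a hindered silyl ether without base.

**C8 methylene (34 ⇐ 33 ⇐ 32).** The C8=CH2 bond is traced to ketone 33 and its dioxolane 32. An alkene at C8 could not pass the photochemical, ozonolysis and hydrogenation steps, so C8 travels as a ketal. The ketone is freed only after the pyrone oxygen is methylated, so no enol oxygen can close onto C8. The forward step is a non-basic methylenation of a hindered, enolisable ketone.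

**Pyranone (32 ⇐ 31 ⇐ 26 + 29; 29 ⇐ 27 + 28).** The O–CH3 bond and then the C11–C3(pyrone) bond are cut. This gives aldehyde 26 and hydroxypyrone 29, which comes in one step from methyl acetoacetate 27 and malonyl dichloride 28. Cutting C9–C11 instead would create C9 late under substrate control. The coupling must work on a congested aldehyde without epimerising C9, and the methylation must give the 2-methoxy-4-pyranone.

**Side chain and C6 (26 ⇐ 25 ⇐ 24 ⇐ 23 ⇐ 21 ⇐ 19 + 20).** The two C3′–CH3 bonds (MeMgBr), the C1′=C2′ bond (ylide 20) and the C6 methylene (from the C6 ketone) are disconnected. C1′ is cut at C1′–C2′ and not at C4–C1′, because the cleavage of the temporary ring delivers C1′ as an aldehyde on an already quaternary C4. Hydrogenation both saturates the chain and frees C11–OH. Keto aldehyde 19 holds all five stereocentres.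

**Temporary bond (19 ⇐ 18 ⇐ 17 ⇐ 16).** Reconnecting C6 to C1′ turns 19 into cyclobutene 18. The C3 carbinol is set on tricycle 16, where the bowl shape exposes one face of the ketone. It is silylated before cleavage, because a free β-hydroxy aldehyde or a 1,3-keto aldehyde at C3/C1′ would fragment.

**Key disconnection (16 ⇐ 15).** C5–C6 and C4–C1′ are cut together. This opens ring B and the cyclobutene and removes the stereocentres C4 and C5. Enone 15 has only the C10 and C9 centres and a pentynyl chain. The forward reaction is an intramolecular enone–alkyne [2+2] photocycloaddition.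

**Ring A (15 ⇐ 12 + 13).** C1–C10 and C4–C5 are cut (Robinson annulation of α-branched aldehyde 12 with pent-1-en-3-one 13). The vinyl ketone brings C3 in as the only free carbonyl, so no differentiation from the masked C8 is needed. The C10 methyl group in 12 is stereochemically irrelevant because C10 becomes planar in the enamine. The annulation must set the quaternary C10 relative to C9.

**Chain adjustments (12 ⇐ 11 ⇐ 10 ⇐ 9 ⇐ 8 ⇐ 6).** These are the C10–CH3 bond (MeI on ester 10), the C8 dioxolane (from ketone 9), the ketone (from nitro compound 8 by a Nef reaction) and the oxidation level of C5. The ester stage lets C8 be unmasked and ketalised without a 1,4-keto aldehyde in the molecule.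

**C8–C9 bond (6 ⇐ 2 + 5; 2 ⇐ 1; 5 ⇐ 3 + 4).** Nitroalkane 2 is an acyl-anion equivalent for C8 that already carries C7, C6 and C1′. It adds to C9 of enal 5 under iminium catalysis, which sets the only stereocentre that nothing else in the molecule can control. The benzyl ether on C11 is present from the start, so no hydroxyl is ever free beside the ring A enone. A lactone-based alternative would release a C11 hydroxyl that could add to C5 of the enone.

## Roads not taken

**Alternative 1: double Michael annulation.** The cut is C4–C5 and C1–C10. Forward, keto ester A1 adds through C4 to C5 of enone ester A2 under chiral phase-transfer catalysis, and the resulting C10 enolate closes onto the vinyl ketone to give dione diester A3.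
- Merits: ring A, two C–C bonds and the C4, C5 and C10 centres arise in one catalytic step from trivial materials, the cis fusion is natural, and no photochemistry is needed. In step count to a decalin it is clearly better than the chosen plan.
- Weak points for this target: C10 carries an ester where a methyl group is needed, and the C4 ester must be homologated at a neopentyl position. The carbonyl sits at C9, where the target needs a carbon substituent, and C8 is unfunctionalised, so a carbonyl transposition and a late C9 stereocentre follow. Enantiocontrol of a phase-transfer double Michael reaction on these partners is less secure than the iminium step used here.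
- Set against it: 16 and 19 already have the C10 methyl, the C8 oxygen, C9 with its carbon and C1′ at the aldehyde level.

**Alternative 2: cationic bicyclisation.** The cut is C4–C5 and C9–C10. Forward, a Lewis acid ionises an allylic C4–O bond, the (Z)-olefin attacks C4 through C5, and a silyl enol ether traps the C10 cation through C9 to give A4.
- Merits: both rings, four stereocentres, the chain with its tertiary alcohol and a two-carbon handle on C11 come in one step. It is the shortest conceivable route to the skeleton.
- Weak points: the ionisation erases the only stereocentre of the precursor, so absolute control would have to come from a chiral counter-ion. The allyl cation can also be attacked at its other terminus. The cis fusion with two quaternary carbons rests on transition-state geometry alone. The C2=C3 alkene of A4 must still be hydrated at the more hindered carbon from the right face, and the malonate must be built into the pyranone ring.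
- Set against it: the chosen plan is longer but sets each centre by a separately defensible element.

**Alternative 3: Knoevenagel–Sakurai union.** The cut is C9–C11 and C11–C3(pyrone). Forward, formaldehyde A6 condenses with pyrone 29, and the methylene dione is attacked by C9 of ring B allylsilane A5 with loss of silicon to give A7.
- Merits: C11, the pyrone and the exocyclic methylene arrive in one step, and no epimerisable C11 aldehyde or separate methylenation is needed. For the last stage it is better than the chosen plan by about three steps.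
- Weak points: it is an end game only and presupposes the complete decalin as an allylsilane. C9 is created last, next to the quaternary C10, under substrate control in a flexible cis-decalin. The regioselective O-methylation remains.
- Set against it: the chosen plan carries C11 and a catalyst-set C9 from step 3, so no late facial selectivity is needed, but it pays with an oxidation, a reductive coupling and a methylenation.

Key step: step 10

Remark: α is the face bearing the C10 methyl group and atom numbers follow the target (C1–C11, C1′–C3′) in all intermediates; compounds 1, 3, 4, 13, 20, 27 and 28 are taken as purchased.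

## Route

Step 1
Reactants: 1 (4-bromobut-1-yn-1-yl)trimethylsilane
Product: 2 trimethyl(4-nitrobut-1-yn-1-yl)silane
Conditions: NaNO2, urea, DMF, rt
Reagents that add atoms: sodium nitrite, [Na+].[O-]N=O
Why: Kornblum displacement of a primary bromide by nitrite gives the nitroalkane, an acyl-anion equivalent for C8 that already carries C7, C6 and C1′.

Step 2
Reactants: 3 (benzyloxy)acetaldehyde; 4 (triphenylphosphoranylidene)acetaldehyde
Product: 5 (2E)-4-(benzyloxy)but-2-enal
Conditions: toluene, 80 °C
Reagents that add atoms: none
Why: Wittig olefination with a formyl-stabilised ylide gives the E enal; the benzyl ether on C11 tolerates the acidic, basic and oxidative steps ahead and is removed later by hydrogenolysis.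

Step 3
Reactants: 2 trimethyl(4-nitrobut-1-yn-1-yl)silane; 5 (2E)-4-(benzyloxy)but-2-enal
Product: 6 (3R)-3-[(benzyloxy)methyl]-4-nitro-7-(trimethylsilyl)hept-6-ynal (both epimers at the nitro carbon)
Conditions: (S)-α,α-diphenylprolinol trimethylsilyl ether (10 mol %), PhCO2H (20 mol %), MeOH, rt
Reagents that add atoms: none
Why: Iminium-catalysed Michael addition of a nitroalkane to an enal; the diphenyl(silyloxy)methyl group shields one face of the E iminium ion, so C8 adds to the open face of C9 and sets it in the required sense (3R here), while the configuration at the nitro carbon is irrelevant.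

Step 4
Reactants: 6 nitro aldehyde
Product: 8 methyl (3R)-3-[(benzyloxy)methyl]-4-nitro-7-(trimethylsilyl)hept-6-ynoate, via carboxylic acid 7 (not isolated)
Conditions: NaClO2, NaH2PO4, 2-methylbut-2-ene, t-BuOH/H2O, 0 °C to rt; then TMSCHN2, MeOH/toluene, 0 °C
Reagents that add atoms: sodium chlorite, [Na+].[O-]Cl=O; (trimethylsilyl)diazomethane, C[Si](C)(C)C=[N+]=[N-]
Why: Pinnick oxidation and diazoalkane esterification bring C5 to the ester level, so that C8 can be unmasked and C10 methylated with no aldehyde in the molecule; C9 is not touched.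

Step 5
Reactants: 8 nitro ester
Product: 9 methyl (3S)-3-[(benzyloxy)methyl]-4-oxo-7-(trimethylsilyl)hept-6-ynoate
Conditions: NaOMe (1.0 equiv), MeOH, 0 °C; then TiCl3 (aq.), NH4OAc, H2O, pH 5–6, rt
Reagents that add atoms: water, O
Why: Reductive Nef reaction: trivalent titanium reduces the nitronate to the imine, which hydrolyses at buffered pH to the ketone; near-neutral conditions spare the benzyloxy group β to the new carbonyl and limit enolisation towards C9 (the descriptor changes only through the priority rules).

Step 6
Reactants: 9 keto ester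
Product: 10 methyl (3S)-4-(benzyloxy)-3-{2-[3-(trimethylsilyl)prop-2-yn-1-yl]-1,3-dioxolan-2-yl}butanoate
Conditions: 1,2-bis(trimethylsilyloxy)ethane, TMSOTf (5 mol %), CH2Cl2, −78 to −20 °C
Reagents that add atoms: 1,2-bis(trimethylsilyloxy)ethane, C[Si](C)(C)OCCO[Si](C)(C)C
Why: Silyl-triflate-catalysed dioxolane formation at low temperature masks C8 without enolising the β,γ-alkynyl ketone, so neither allene formation nor epimerisation at C9 is expected.

Step 7
Reactants: 10 ketal ester
Product: 11 methyl (2RS,3S)-4-(benzyloxy)-2-methyl-3-{2-[3-(trimethylsilyl)prop-2-yn-1-yl]-1,3-dioxolan-2-yl}butanoate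
Conditions: LiN(i-Pr)2, THF, −78 °C; then MeI
Reagents that add atoms: iodomethane, CI
Why: Ester enolate alkylation installs the C10 methyl group; the new centre needs no control because it becomes planar again in the enamine of step 9.

Step 8
Reactants: 11 methylated ester
Product: 12 (2RS,3S)-4-(benzyloxy)-2-methyl-3-{2-[3-(trimethylsilyl)prop-2-yn-1-yl]-1,3-dioxolan-2-yl}butanal
Conditions: i-Bu2AlH (1.1 equiv), CH2Cl2, −78 °C
Reagents that add atoms: none
Why: Partial reduction of the hindered methyl ester stops at the aluminium hemiacetal and gives the α-branched aldehyde on work-up.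

Step 9
Reactants: 12 α-branched aldehyde; 13 pent-1-en-3-one
Product: 15 (4R)-4-{(1S)-2-(benzyloxy)-1-[2-(prop-2-yn-1-yl)-1,3-dioxolan-2-yl]ethyl}-2,4-dimethylcyclohex-2-en-1-one, via keto aldehyde 14 (not isolated)
Conditions: (R)-N-(4-dodecylphenylsulfonyl)pyrrolidine-2-carboxamide (20 mol %), ClCH2CH2Cl, rt; then KOH, MeOH, rt
Reagents that add atoms: none
Why: Amine-catalysed Robinson annulation of an α-branched aldehyde: the E enamine adds to the enone held by the sulfonamide N–H of the D-proline-derived catalyst, which delivers C1 to the face of C10 that is also open with respect to C9 (anti to the dioxolane branch), so catalyst and substrate should reinforce each other and give the (R) quaternary centre. Methanolic KOH then closes ring A by aldol condensation of C4 onto C5 and cleaves the alkynyl silane.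

Step 10
Reactants: 15 ring A enone with pentynyl chain on C10
Product: 16 cyclobutene ketone (tricycle: C3 ketone; cyclobutene C4–C5–C6=C1′; ring B closed by C5–C6; C8 dioxolane; 9β-CH2OBn; 4α-methyl; 5α-H; 10α-methyl)
Conditions: hν (365 nm), degassed MeCN (5 mM), rt, stopped at full conversion
Reagents that add atoms: none
Why: Excitation of the enone and intersystem crossing give the triplet, whose β carbon C5 attacks the inner alkyne carbon C6; the triplet 1,4-diradical (vinyl radical at C1′, α-keto radical at C4) then closes C4–C1′ after spin inversion. The closest known reaction type is the intramolecular enone–alkyne [2+2] photocycloaddition to a cyclobutene, here with the chain on the γ carbon of the enone. Ring B closes in a 6-exo-dig mode (C5 onto C6 through C10, C9, C8, C7); the chain length rules out a five-membered first ring, and the other modes would need seven- or eight-membered rings, while the cyclobutene closes by diradical recombination. C5 is controlled by C10: the chain reaches only the face of C5 syn to C9, so the ring fusion is cis and H5 is α. C4 is fixed by the four-membered ring, which can only be cis-fused to ring A, so C1′ lands on the β face beside C6 and the C4 methyl stays α. The step needs the straight regiochemistry and complete face selectivity, both secured by the chain and the C10 centre. It also needs chemoselectivity against secondary photoreactions of the β,γ-unsaturated ketone product (1,3-acyl shift), addressed by irradiating only the long-wavelength band and stopping at full conversion. The C9 centre, the dioxolane and the benzyl ether are spectators.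

Step 11
Reactants: 16 cyclobutene ketone
Product: 17 cyclobutene alcohol (3β-hydroxy, 3S; otherwise as 16)
Conditions: NaBH4, MeOH/CH2Cl2, −20 to 0 °C
Reagents that add atoms: none
Why: Hydride reduction from the convex α face of the bowl-shaped tricycle (the β face is covered by the cyclobutene and ring B, with C6 in a 1,3 relation to C3) should give the 3β alcohol, cis to C1′.

Step 12
Reactants: 17 cyclobutene alcohol
Product: 18 cyclobutene silyl ether (3β-OSi(t-Bu)Me2; otherwise as 17)
Conditions: TBSOTf, 2,6-lutidine, CH2Cl2, 0 °C
Reagents that add atoms: tert-butyldimethylsilyl trifluoromethanesulfonate, CC(C)(C)[Si](C)(C)OS(=O)(=O)C(F)(F)F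
Why: Silylation of the hindered secondary alcohol; the ether carries C3–O through the oxidative, organometallic and acidic steps and prevents retro-aldol cleavage once C1′ is an aldehyde.

Step 13
Reactants: 18 cyclobutene silyl ether
Product: 19 keto aldehyde (cis-decalin: C6 ketone; 4β-CHO; 4α-methyl; 3β-OTBS; 5α-H; 10α-methyl; C8 dioxolane; 9β-CH2OBn)
Conditions: O3, pyridine (3 equiv), CH2Cl2, −78 °C
Reagents that add atoms: ozone, [O-][O+]=O
Why: Ozonolysis of the strained and only C=C bond cuts the temporary C6–C1′ bond and leaves the C6 ketone and the C4 aldehyde; pyridine decomposes the carbonyl oxide directly, so no basic or peroxide work-up is needed and C5, now α to a ketone, keeps its configuration.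

Step 14
Reactants: 19 keto aldehyde; 20 methyl (triphenylphosphoranylidene)acetate
Product: 21 keto enoate (as 19 with 4β-[(E)-CH=CH–CO2Me])
Conditions: toluene, 90 °C
Reagents that add atoms: none
Why: Wittig olefination with a stabilised ylide is selective for the aldehyde over the C6 ketone and gives the E enoate (C1′=C2′, C3′) under neutral conditions that do not enolise C6.

Step 15
Reactants: 21 keto enoate
Product: 23 enoate (as 21 with CH2 at C6), via tosylhydrazone 22 (not isolated)
Conditions: TsNHNH2, MeOH/THF, 50 °C; then catecholborane, CHCl3, 0 °C; then NaOAc·3H2O, reflux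
Reagents that add atoms: none
Why: Tosylhydrazone formation and catecholborane reduction (hydride addition to C=N, loss of sulfinate, loss of N2 from the diazene) convert the C6 carbonyl into CH2 under mild, non-basic conditions that leave enoate, ketal and silyl ether alone.

Step 16
Reactants: 23 enoate
Product: 24 hydroxy ester (4β-CH2CH2CO2Me; 9β-CH2OH; otherwise as 23)
Conditions: H2 (1 atm), Pd/C (10 %), EtOAc, rt
Reagents that add atoms: none
Why: Catalytic hydrogenation saturates C1′=C2′ and cleaves the benzyl ether in one operation; no other reducible group is present at this stage.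

Step 17
Reactants: 24 hydroxy ester
Product: 25 diol (4β-CH2CH2C(CH3)2OH; 9β-CH2OH; 3β-OTBS; C8 dioxolane)
Conditions: MeMgBr (5 equiv), THF, 0 °C to rt
Reagents that add atoms: methylmagnesium bromide, C[Mg]Br
Why: Double Grignard addition to the methyl ester gives the C3′ dimethyl carbinol; ketal, silyl ether and the magnesium alkoxide of C11–OH are inert.

Step 18
Reactants: 25 diol
Product: 26 aldehyde (9β-CHO; otherwise as 25)
Conditions: Dess–Martin periodinane, NaHCO3, CH2Cl2, 0 °C to rt
Reagents that add atoms: none
Why: Buffered Dess–Martin oxidation converts the primary C11 alcohol into the aldehyde, leaves the tertiary alcohol alone and should not epimerise C9, which is flanked by two fully substituted carbons.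

Step 19
Reactants: 27 methyl acetoacetate; 28 malonyl dichloride
Product: 29 methyl 4-hydroxy-6-methyl-2-oxo-2H-pyran-5-carboxylate
Conditions: CH2Cl2, rt then 40 °C
Reagents that add atoms: none
Why: C-acylation of the keto ester at its central carbon followed by O-acylation of the enol by the second acid chloride (pyrone synthesis from malonyl dichloride and a 1,3-dicarbonyl compound) gives the 4-hydroxy-2-pyrone.

Step 20
Reactants: 26 aldehyde; 29 hydroxypyrone
Product: 31 pyrone adduct (9β-CH2 bonded to C3 of the 4-hydroxy-5-methoxycarbonyl-6-methyl-2-pyrone; otherwise as 26), via alkylidene pyrandione 30 (not isolated)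
Conditions: L-proline (20 mol %), Hantzsch ester (1.2 equiv), CH2Cl2, rt
Reagents that add atoms: none
Why: Three-component reductive alkylation: Knoevenagel condensation of the aldehyde with C3 of the pyrone gives the alkylidene dione, which is reduced at once by conjugate hydride transfer from the Hantzsch ester. C8 is still masked, so neither a β-keto aldehyde nor a β,γ-unsaturated aldehyde is ever present.

Step 21
Reactants: 31 pyrone adduct
Product: 32 methoxypyranone ketal (2-methoxy-4-pyranone; otherwise as 31)
Conditions: MeOTf (1.2 equiv), 2,6-di-tert-butyl-4-methylpyridine, CH2Cl2, 0 °C to rt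
Reagents that add atoms: methyl trifluoromethanesulfonate, COS(=O)(=O)C(F)(F)F
Why: Methylation of the neutral 4-hydroxy-2-pyrone with a hard electrophile occurs at the lactone carbonyl oxygen and, after proton loss, gives the 2-methoxy-4-pyranone (the established route to α-methoxy-γ-pyrones); the hindered base takes up the acid and does not deprotonate the tertiary alcohol.

Step 22
Reactants: 32 methoxypyranone ketal
Product: 33 methoxypyranone ketone (C8 ketone; otherwise as 32)
Conditions: HCl (1 M, aq.), THF, rt
Reagents that add atoms: water, O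
Why: Acid hydrolysis of the dioxolane frees the C8 ketone only after the pyrone oxygen is methylated, so no enol oxygen can close onto C8; the hindered silyl ether and the tertiary alcohol should survive dilute acid at rt.

Step 23
Reactants: 33 methoxypyranone ketone
Product: 34 methylene alcohol (C8=CH2; free tertiary C3′–OH; 3β-OTBS)
Conditions: Zn, CH2Br2, TiCl4, THF/CH2Cl2, 0 °C to rt
Reagents that add atoms: dibromomethane, BrCBr
Why: Takai–Lombardo methylenation is non-basic, so the enolisable C8 ketone becomes the exocyclic methylene without epimerisation at C9; esters, the pyranone and free hydroxyl groups are tolerated.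

Step 24
Reactants: 34 methylene alcohol
Product: 35 silyl formate (C3′–OCHO; 3β-OTBS)
Conditions: AcOCHO, pyridine, DMAP (cat.), CH2Cl2, 0 °C to rt
Reagents that add atoms: acetic formic anhydride, CC(=O)OC=O
Why: Formyl transfer from the mixed anhydride is fast enough to acylate the tertiary alcohol, the only free hydroxyl group.

Step 25
Reactants: 35 silyl formate
Product: 36 CNP0292250.1
Conditions: HF·pyridine, pyridine, THF, 0 °C to rt
Reagents that add atoms: none
Why: Fluoride cleavage of the silyl ether under weakly acidic, non-nucleophilic conditions frees the C3 alcohol and should leave the tertiary formate, the methyl ester, the pyranone and the exocyclic alkene untouched.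

## Compound list

1 | (4-bromobut-1-yn-1-yl)trimethylsilane | C[Si](C)(C)C#CCCBr | starting material
2 | trimethyl(4-nitrobut-1-yn-1-yl)silane | C[Si](C)(C)C#CCC[N+](=O)[O-] | intermediate
3 | (benzyloxy)acetaldehyde | O=CCOCc1ccccc1 | starting material
4 | (triphenylphosphoranylidene)acetaldehyde | O=CC=P(c1ccccc1)(c1ccccc1)c1ccccc1 | starting material
5 | (2E)-4-(benzyloxy)but-2-enal | O=C/C=C/COCc1ccccc1 | intermediate
6 | (3R)-3-[(benzyloxy)methyl]-4-nitro-7-(trimethylsilyl)hept-6-ynal, both C4 epimers | O=CC[C@@H](COCc1ccccc1)C(CC#C[Si](C)(C)C)[N+](=O)[O-] | intermediate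
7 | (3R)-3-[(benzyloxy)methyl]-4-nitro-7-(trimethylsilyl)hept-6-ynoic acid | OC(=O)C[C@@H](COCc1ccccc1)C(CC#C[Si](C)(C)C)[N+](=O)[O-] | intermediate (not isolated)
8 | methyl (3R)-3-[(benzyloxy)methyl]-4-nitro-7-(trimethylsilyl)hept-6-ynoate | COC(=O)C[C@@H](COCc1ccccc1)C(CC#C[Si](C)(C)C)[N+](=O)[O-] | intermediate
9 | methyl (3S)-3-[(benzyloxy)methyl]-4-oxo-7-(trimethylsilyl)hept-6-ynoate | COC(=O)C[C@@H](COCc1ccccc1)C(=O)CC#C[Si](C)(C)C | intermediate
10 | methyl (3S)-4-(benzyloxy)-3-{2-[3-(trimethylsilyl)prop-2-yn-1-yl]-1,3-dioxolan-2-yl}butanoate | COC(=O)C[C@@H](COCc1ccccc1)C1(CC#C[Si](C)(C)C)OCCO1 | intermediate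
11 | methyl (2RS,3S)-4-(benzyloxy)-2-methyl-3-{2-[3-(trimethylsilyl)prop-2-yn-1-yl]-1,3-dioxolan-2-yl}butanoate | COC(=O)C(C)[C@@H](COCc1ccccc1)C1(CC#C[Si](C)(C)C)OCCO1 | intermediate
12 | (2RS,3S)-4-(benzyloxy)-2-methyl-3-{2-[3-(trimethylsilyl)prop-2-yn-1-yl]-1,3-dioxolan-2-yl}butanal | O=CC(C)[C@@H](COCc1ccccc1)C1(CC#C[Si](C)(C)C)OCCO1 | intermediate
13 | pent-1-en-3-one | C=CC(=O)CC | starting material
14 | (2S,3S)-4-(benzyloxy)-2-methyl-2-(3-oxopentyl)-3-{2-[3-(trimethylsilyl)prop-2-yn-1-yl]-1,3-dioxolan-2-yl}butanal | O=C[C@@](C)(CCC(=O)CC)[C@@H](COCc1ccccc1)C1(CC#C[Si](C)(C)C)OCCO1 | intermediate (not isolated)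
15 | (4R)-4-{(1S)-2-(benzyloxy)-1-[2-(prop-2-yn-1-yl)-1,3-dioxolan-2-yl]ethyl}-2,4-dimethylcyclohex-2-en-1-one | O=C1CC[C@](C)(C=C1C)[C@@H](COCc1ccccc1)C2(OCCO2)CC#C | intermediate (precursor of the key step)
16 | cyclobutene ketone: tricyclic photoadduct, C3 ketone, cyclobutene C4–C5–C6=C1′, C8 dioxolane, 9β-CH2OBn, 4α-Me, 5α-H, 10α-Me | C13(OCCO1)CC(=C4)[C@H]2[C@]4(C)C(=O)CC[C@@]2(C)[C@H]3COCc5ccccc5 | intermediate (product of the key step)
17 | cyclobutene alcohol: (3S)-3β-hydroxy derivative of 16 | C13(OCCO1)CC(=C4)[C@H]2[C@]4(C)[C@@H](O)CC[C@@]2(C)[C@H]3COCc5ccccc5 | intermediate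
18 | cyclobutene silyl ether: 3β-tert-butyldimethylsilyl ether of 17 | C13(OCCO1)CC(=C4)[C@H]2[C@]4(C)[C@@H](O[Si](C)(C)C(C)(C)C)CC[C@@]2(C)[C@H]3COCc5ccccc5 | intermediate
19 | keto aldehyde: cis-decalin, C6 ketone, 4β-CHO, 4α-Me, 3β-OTBS, 5α-H, 10α-Me, C8 dioxolane, 9β-CH2OBn | C13(OCCO1)CC(=O)[C@H]2[C@@](C)(C=O)[C@@H](O[Si](C)(C)C(C)(C)C)CC[C@@]2(C)[C@H]3COCc4ccccc4 | intermediate
20 | methyl (triphenylphosphoranylidene)acetate | COC(=O)C=P(c1ccccc1)(c1ccccc1)c1ccccc1 | starting material
21 | keto enoate: 19 with 4β-[(E)-2-(methoxycarbonyl)ethenyl] | C13(OCCO1)CC(=O)[C@H]2[C@@](C)(/C=C/C(=O)OC)[C@@H](O[Si](C)(C)C(C)(C)C)CC[C@@]2(C)[C@H]3COCc4ccccc4 | intermediate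
22 | C6 tosylhydrazone of 21 | C13(OCCO1)CC(=NNS(=O)(=O)c4ccc(C)cc4)[C@H]2[C@@](C)(/C=C/C(=O)OC)[C@@H](O[Si](C)(C)C(C)(C)C)CC[C@@]2(C)[C@H]3COCc5ccccc5 | intermediate (not isolated)
23 | enoate: 21 with CH2 at C6 | C13(OCCO1)CC[C@H]2[C@@](C)(/C=C/C(=O)OC)[C@@H](O[Si](C)(C)C(C)(C)C)CC[C@@]2(C)[C@H]3COCc4ccccc4 | intermediate
24 | hydroxy ester: 4β-CH2CH2CO2Me, 9β-CH2OH | C13(OCCO1)CC[C@H]2[C@@](C)(CCC(=O)OC)[C@@H](O[Si](C)(C)C(C)(C)C)CC[C@@]2(C)[C@H]3CO | intermediate
25 | diol: 4β-(3-hydroxy-3-methylbutyl), 9β-CH2OH | C13(OCCO1)CC[C@H]2[C@@](C)(CCC(C)(C)O)[C@@H](O[Si](C)(C)C(C)(C)C)CC[C@@]2(C)[C@H]3CO | intermediate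
26 | aldehyde: 9β-CHO | C13(OCCO1)CC[C@H]2[C@@](C)(CCC(C)(C)O)[C@@H](O[Si](C)(C)C(C)(C)C)CC[C@@]2(C)[C@H]3C=O | intermediate
27 | methyl acetoacetate | CC(=O)CC(=O)OC | starting material
28 | malonyl dichloride | O=C(Cl)CC(Cl)=O | starting material
29 | methyl 4-hydroxy-6-methyl-2-oxo-2H-pyran-5-carboxylate | COC(=O)c1c(C)oc(=O)cc1O | intermediate
30 | alkylidene pyrandione: C11=C3 Knoevenagel adduct of 26 and 29 | C13(OCCO1)CC[C@H]2[C@@](C)(CCC(C)(C)O)[C@@H](O[Si](C)(C)C(C)(C)C)CC[C@@]2(C)[C@H]3C=C4C(=O)OC(C)=C(C(=O)OC)C4=O | intermediate (not isolated)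
31 | pyrone adduct: 9β-CH2 on C3 of the 4-hydroxy-2-pyrone | C13(OCCO1)CC[C@H]2[C@@](C)(CCC(C)(C)O)[C@@H](O[Si](C)(C)C(C)(C)C)CC[C@@]2(C)[C@H]3Cc4c(O)c(C(=O)OC)c(C)oc4=O | intermediate
32 | methoxypyranone ketal: 2-methoxy-4-pyranone, C8 dioxolane | C13(OCCO1)CC[C@H]2[C@@](C)(CCC(C)(C)O)[C@@H](O[Si](C)(C)C(C)(C)C)CC[C@@]2(C)[C@H]3Cc4c(OC)oc(C)c(C(=O)OC)c4=O | intermediate
33 | methoxypyranone ketone: C8 ketone | O=C1CC[C@H]2[C@@](C)(CCC(C)(C)O)[C@@H](O[Si](C)(C)C(C)(C)C)CC[C@@]2(C)[C@H]1Cc1c(OC)oc(C)c(C(=O)OC)c1=O | intermediate
34 | methylene alcohol: C8=CH2, tertiary C3′–OH, 3β-OTBS | C=C1CC[C@H]2[C@@](C)(CCC(C)(C)O)[C@@H](O[Si](C)(C)C(C)(C)C)CC[C@@]2(C)[C@H]1Cc1c(OC)oc(C)c(C(=O)OC)c1=O | intermediate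
35 | silyl formate: C3′–OCHO, 3β-OTBS | C=C1CC[C@H]2[C@@](C)(CCC(C)(C)OC=O)[C@@H](O[Si](C)(C)C(C)(C)C)CC[C@@]2(C)[C@H]1Cc1c(OC)oc(C)c(C(=O)OC)c1=O | intermediate
36 | CNP0292250.1 | C=C1CC[C@H]2[C@@](C)(CCC(C)(C)OC=O)[C@@H](O)CC[C@@]2(C)[C@H]1Cc1c(OC)oc(C)c(C(=O)OC)c1=O | target

## Step count and least certain steps

Total: 25 steps. Longest linear sequence: 23 steps (1 to 36 through steps 1, 3–18 and 20–25; steps 2 and 19 make the side components 5 and 29).

**Step 10 (key step).** The cyclobutene product is a β,γ-unsaturated ketone and may be consumed by secondary photoreaction (1,3-acyl shift). Addition to the unactivated alkyne may also be slow enough for hydrogen abstraction by the excited enone to compete. Fallback: the alkyne of 15 is converted with Et4NCl3 into the (E)-1,2-dichloroalkene F1. Irradiation under the same conditions gives the saturated dichlorocyclobutane adduct F2, which cannot undergo the acyl shift. Reductive elimination with Zn in AcOH/EtOH then gives cyclobutene 16, where the route is rejoined.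

**Step 9.** Enamine formation from the congested aldehyde may be slow, and facial selectivity at C10 may be poor if catalyst and C9 centre do not reinforce each other as modelled. Fallback: 12 is condensed with (S)-1-phenylethanamine to the imine F3, whose secondary enamine tautomer adds to 13 on gentle heating in THF (auxiliary-controlled Michael addition) to give the keto imine F4. Aqueous AcOH hydrolyses F4 to 14, which is closed to 15 with KOH in MeOH as in the main route.

**Step 11.** Hydride delivery to the concave face, or poor facial selectivity next to the quaternary C4, would give the 3α alcohol. Fallback: reagent-controlled Corey–Bakshi–Shibata reduction of 16 with (R)-2-methyl-CBS-oxazaborolidine and BH3·SMe2, which distinguishes the quaternary C4 side from the C2 methylene side and should deliver the (3S) alcohol 17 directly; no new compound arises.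

**Step 15.** Hydrazone formation at the hindered C6 ketone may fail, or C5 may epimerise through the ene-hydrazine tautomer. Fallback: 21 is reduced with NaBH4 to the C6 alcohol F5 and converted with phenyl chlorothionoformate and pyridine into the thionocarbonate F6. Barton–McCombie deoxygenation (Bu3SnH, AIBN, toluene, 80 °C) then gives 23.

**Step 20.** Condensation at the congested aldehyde may be slow, C9 may epimerise through an enamine or through the alkylidene intermediate, and a second pyrone may add. Fallback: 29 is iodinated at C3 with N-iodosuccinimide to the iodopyrone F7 and O-methylated with MeOTf to the iodo-γ-pyranone F8. Iodine–magnesium exchange (i-PrMgCl·LiCl, THF, −40 °C) and addition to 26 give the carbinol F9. Acylation with 1,1′-thiocarbonyldiimidazole gives the imidazolide F10, and Barton–McCombie reduction (Bu3SnH, AIBN) gives 32, so step 21 is bypassed.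

**Step 25.** Cleavage of the hindered silyl ether may be slow, and forcing conditions would endanger the formate. Fallback: the silyl group is removed before the formate exists. Treating 34 with Bu4NF (THF, 50 °C) gives the diol F11. Selective silylation of the secondary hydroxyl (Et3SiCl, imidazole, DMF) gives the triethylsilyl ether F12, formylation as in step 24 gives F13, and brief treatment with HF·pyridine at 0 °C gives 36.

## Further compounds

F1 | step 10 | (4R)-4-{(1S)-2-(benzyloxy)-1-[2-((E)-2,3-dichloroprop-2-en-1-yl)-1,3-dioxolan-2-yl]ethyl}-2,4-dimethylcyclohex-2-en-1-one | O=C1CC[C@](C)(C=C1C)[C@@H](COCc1ccccc1)C2(OCCO2)C/C(Cl)=C\Cl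
F2 | step 10 | dichlorocyclobutane adduct: 16 with Cl on C6 and on C1′ instead of the C6=C1′ double bond | C13(OCCO1)CC(Cl)(C4Cl)[C@H]2[C@]4(C)C(=O)CC[C@@]2(C)[C@H]3COCc5ccccc5
F3 | step 9 | N-[(1S)-1-phenylethyl] imine of 12 | C[C@H](N=CC(C)[C@@H](COCc1ccccc1)C1(CC#C[Si](C)(C)C)OCCO1)c1ccccc1
F4 | step 9 | N-[(1S)-1-phenylethyl] imine of 14 | C[C@H](N=C[C@@](C)(CCC(=O)CC)[C@@H](COCc1ccccc1)C1(CC#C[Si](C)(C)C)OCCO1)c1ccccc1
F0 | step 11 | none | none
F5 | step 15 | C6 alcohol of 21 | C13(OCCO1)CC(O)[C@H]2[C@@](C)(/C=C/C(=O)OC)[C@@H](O[Si](C)(C)C(C)(C)C)CC[C@@]2(C)[C@H]3COCc4ccccc4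
F6 | step 15 | O-phenyl thionocarbonate of F5 | C13(OCCO1)CC(OC(=S)Oc4ccccc4)[C@H]2[C@@](C)(/C=C/C(=O)OC)[C@@H](O[Si](C)(C)C(C)(C)C)CC[C@@]2(C)[C@H]3COCc5ccccc5
F7 | step 20 | methyl 4-hydroxy-3-iodo-6-methyl-2-oxo-2H-pyran-5-carboxylate | COC(=O)c1c(C)oc(=O)c(I)c1O
F8 | step 20 | methyl 5-iodo-6-methoxy-2-methyl-4-oxo-4H-pyran-3-carboxylate | COC(=O)c1c(C)oc(OC)c(I)c1=O
F9 | step 20 | C11 carbinol: adduct of the pyranyl Grignard reagent from F8 with 26 | C13(OCCO1)CC[C@H]2[C@@](C)(CCC(C)(C)O)[C@@H](O[Si](C)(C)C(C)(C)C)CC[C@@]2(C)[C@H]3C(O)c4c(OC)oc(C)c(C(=O)OC)c4=O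
F10 | step 20 | O-(imidazol-1-ylthiocarbonyl) derivative of F9 | C13(OCCO1)CC[C@H]2[C@@](C)(CCC(C)(C)O)[C@@H](O[Si](C)(C)C(C)(C)C)CC[C@@]2(C)[C@H]3C(OC(=S)n4ccnc4)c5c(OC)oc(C)c(C(=O)OC)c5=O
F11 | step 25 | diol: 34 without the silyl group | C=C1CC[C@H]2[C@@](C)(CCC(C)(C)O)[C@@H](O)CC[C@@]2(C)[C@H]1Cc1c(OC)oc(C)c(C(=O)OC)c1=O
F12 | step 25 | 3β-triethylsilyl ether of F11 | C=C1CC[C@H]2[C@@](C)(CCC(C)(C)O)[C@@H](O[Si](CC)(CC)CC)CC[C@@]2(C)[C@H]1Cc1c(OC)oc(C)c(C(=O)OC)c1=O
F13 | step 25 | tertiary formate of F12 | C=C1CC[C@H]2[C@@](C)(CCC(C)(C)OC=O)[C@@H](O[Si](CC)(CC)CC)CC[C@@]2(C)[C@H]1Cc1c(OC)oc(C)c(C(=O)OC)c1=O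
A1 | alternative 1 | methyl 2-methyl-3-oxopent-4-enoate | C=CC(=O)C(C)C(=O)OC
A2 | alternative 1 | methyl 6-oxocyclohex-1-ene-1-carboxylate | O=C1CCCC=C1C(=O)OC
A3 | alternative 1 | cis-decalin-3,9-dione with methyl esters at C4 and C10 | C1CC[C@H]2[C@@](C)(C(=O)OC)C(=O)CC[C@@]2(C(=O)OC)C1=O
A4 | alternative 2 | cis-fused 2-en-8-one with free tertiary alcohol chain and C11 malonate | O=C1CC[C@H]2[C@@](C)(CCC(C)(C)O)C=CC[C@@]2(C)[C@H]1CC(C(=O)OC)C(=O)OC
A5 | alternative 3 | ring B allylsilane: C8=C9 alkene with CH2SiMe3 on C8, 3β-OTBS, triethylsilyl ether on C3′ | C[Si](C)(C)CC1CC[C@H]2[C@@](C)(CCC(C)(C)O[Si](CC)(CC)CC)[C@@H](O[Si](C)(C)C(C)(C)C)CC[C@@]2(C)C=1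
A6 | alternative 3 | formaldehyde | C=O
A7 | alternative 3 | 3-(decalinylmethyl)-4-hydroxy-2-pyrone with C8 exocyclic methylene | C=C1CC[C@H]2[C@@](C)(CCC(C)(C)O[Si](CC)(CC)CC)[C@@H](O[Si](C)(C)C(C)(C)C)CC[C@@]2(C)[C@H]1Cc1c(O)c(C(=O)OC)c(C)oc1=O
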